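## Retrosynthetic overview

1. Target ⇐ 8,9-alkene ester: bromohydrin formation and base closure put the oxirane on the β face and free the phenol in the same pot. The ester ⇐ diol + CO + silyl-protected 4-iodophenol (carbonylative esterification).
2. Diol ⇐ β,γ-unsaturated hydroazulenone by chelation-controlled reduction (sets C-6).
3. Key step: hydroazulenone ⇐ cis-hydrindenone by one-carbon ring expansion (diazoalkane insertion with 1,2-alkenyl shift); the seven-membered ring is formed last.
4. Hydrindenone ⇐ saturated bicyclic ketol by α-methylation and dehydrogenation.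
5. Ketol ⇐ 3-methylcyclohex-2-enone + 1-isopropylcyclopropanol by asymmetric homoenolate conjugate addition/aldol annulation (sets C-1, C-4, C-5). Ring order: six-membered ring (bought) → five-membered ring → seven-membered ring by expansion.

Assumption: the SMILES is read as written, i.e. the cis-fused daucane (1S,4R,5S,6R,8R,9S) with the oxirane oxygen on the face of the angular methyl group.

Conventions: daucane locants are used in the text (C-1 angular methyl carbon, C-2/C-3 ring CH2, C-4 carbinol carbon with isopropyl, C-5 ring-fusion CH, C-6 acyloxy carbon, C-7 CH2, C-8 methyl-bearing carbon, C-9, C-10). β is the face of the C-1 methyl group. Imidazolinium salt A is (4S,5S)-4,5-diphenyl-1-(2-sulfonatophenyl)-3-(2,4,6-trimethylphenyl)-4,5-dihydro-1H-imidazol-3-ium (zwitterion), the precursor of a bidentate sulfonate N-heterocyclic carbene. The enantiomer of A is used if it proves to be the one that gives the 7aR centre of 6.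

## Route

Step 1
Reactants: 1 methyl 2-methylpropanoate
Product: 2 1-(propan-2-yl)cyclopropan-1-ol
Conditions: EtMgBr (2.4 equiv), Ti(OiPr)4 (20 mol %), Et2O, 0 → 20 °C; aq NH4Cl
Reagents that add atoms: ethylmagnesium bromide, CC[Mg]Br
Why: Kulinkovich cyclopropanation: the titanacyclopropane formed from EtMgBr and Ti(OiPr)4 adds twice to the ester carbonyl as a 1,2-dicarbanion equivalent; no stereocentre is formed.

Step 2
Reactants: 2 1-(propan-2-yl)cyclopropan-1-ol; 3 3-methylcyclohex-2-en-1-one
Product: 6 (3R,3aR,7aR)-3-hydroxy-7a-methyl-3-(propan-2-yl)octahydro-4H-inden-4-one, via zinc homoenolate 4 (not isolated), via zinc enolate 5 (not isolated)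
Conditions: 2 (2.4 equiv), Et2Zn (1.2 equiv), THF, 0 → 40 °C; then Cu(OTf)2 (5 mol %), imidazolinium salt A (6 mol %), 3 (1.0 equiv), −20 → 20 °C; aq NH4Cl
Reagents that add atoms: none
Why: Proposed new method: strain-driven opening of the zinc cyclopropoxide gives a β-zincio ketone (homoenolate, no ethyl group left on zinc) that transmetalates to a chiral carbene-bound monovalent copper centre, which adds the alkyl group to one face of the β-methyl enone as simple dialkylzincs do with this catalyst class (sets quaternary C-1), and the regiodefined zinc enolate is then trapped by the tethered isopropyl ketone through a zinc-bridged 5-(enolexo)-exo-trig aldol transition state that enforces cis ring fusion (C-5) and places the C-4 oxygen syn to the C-6 carbonyl (C-4); the closest known reactions are copper–carbene asymmetric conjugate addition of dialkylzincs to 3-methylcyclohexenone, copper-catalysed conjugate addition of zinc ester homoenolates, and conjugate addition–aldol annulation.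

Step 3
Reactants: 6 (3R,3aR,7aR)-3-hydroxy-7a-methyl-3-(propan-2-yl)octahydro-4H-inden-4-one
Product: 7 (3R,3aR,7aR)-3-hydroxy-5,7a-dimethyl-3-(propan-2-yl)octahydro-4H-inden-4-one (mixture of epimers at the new methyl-bearing carbon)
Conditions: LiN(iPr)2 (2.3 equiv), THF, −78 °C; MeI (1.1 equiv), −78 → −40 °C; aq NH4Cl
Reagents that add atoms: iodomethane, CI
Why: Kinetic enolate alkylation: once the tertiary alkoxide has formed, LiN(iPr)2 removes a proton from the unhindered C-8 methylene and not from the C-5 methine, the enolised ketone cannot undergo retro-aldol cleavage, and MeI alkylates C-8; the new C-8 centre forms as a mixture that is erased in step 4.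

Step 4
Reactants: 7 (3R,3aR,7aR)-3-hydroxy-5,7a-dimethyl-3-(propan-2-yl)octahydro-4H-inden-4-one
Product: 9 (3R,3aR,7aS)-5,7a-dimethyl-3-(propan-2-yl)-3-[(trimethylsilyl)oxy]-1,2,3,3a,7,7a-hexahydro-4H-inden-4-one, via bis-silyl enol ether 8 (not isolated)
Conditions: TMSOTf (2.5 equiv), Et3N (4 equiv), CH2Cl2, 0 °C; then Pd(OAc)2 (10 mol %), O2 (1 atm), DMSO, 25 °C
Reagents that add atoms: trimethylsilyl trifluoromethanesulfonate, C[Si](C)(C)OS(=O)(=O)C(F)(F)F
Why: Saegusa–Ito dehydrogenation (aerobic, catalytic in palladium): soft enolisation silylates the tertiary hydroxyl and gives the more accessible and more stable C-6/C-8 silyl enol ether (C-5 lies between two fully substituted carbons), and β-hydride elimination from the palladium enolate can only give the C-8/C-9 enone because C-4 carries no hydrogen; the tertiary silyl ether is kept as protection for step 5.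

Step 5
Reactants: 9 (3R,3aR,7aS)-5,7a-dimethyl-3-(propan-2-yl)-3-[(trimethylsilyl)oxy]-1,2,3,3a,7,7a-hexahydro-4H-inden-4-one
Product: 11 (3R,3aR,8aS)-3-hydroxy-6,8a-dimethyl-3-(propan-2-yl)-2,3,3a,5,8,8a-hexahydroazulen-4(1H)-one, via C-silyl ketone 10 (not isolated)
Conditions: TMSCHN2 (1.5 equiv), Me3Al (1.2 equiv), CH2Cl2, −78 → −20 °C; MeOH quench; then Bu4NF, AcOH, THF, 0 °C
Reagents that add atoms: (trimethylsilyl)diazomethane, C[Si](C)(C)C=[N+]=[N-]
Why: Lewis-acid-promoted diazoalkane homologation (Tiffeneau–Demjanov-type ring expansion): TMSCHN2 adds to the Me3Al-activated C-6 carbonyl and, with loss of N2, the alkenyl carbon C-8 undergoes the 1,2-shift in preference to the neopentyl-type C-5 methine, which gives the cycloheptenone with the alkene already in the β,γ (C-8/C-9) position; the C-silyl group blocks a second insertion, and buffered fluoride removes both silyl groups with kinetic α-protonation so that neither the alkene nor C-5 moves.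

Step 6
Reactants: 11 (3R,3aR,8aS)-3-hydroxy-6,8a-dimethyl-3-(propan-2-yl)-2,3,3a,5,8,8a-hexahydroazulen-4(1H)-one
Product: 12 (3R,3aS,4R,8aS)-6,8a-dimethyl-3-(propan-2-yl)-1,2,3,3a,4,5,8,8a-octahydroazulene-3,4-diol
Conditions: Zn(BH4)2, Et2O, −20 → 0 °C; aq NH4Cl
Reagents that add atoms: none
Why: Chelation-controlled (Cram-chelate) carbonyl reduction: zinc bridges the C-4 oxygen and the C-6 carbonyl, and hydride adds to the carbonyl face flanked by H-5 and not by quaternary C-1, giving the 6R alcohol (H-6 cis to H-5); the neutral reagent does not move the β,γ-alkene into conjugation.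

Step 7
Reactants: 13 4-iodophenol
Product: 14 tert-butyl(4-iodophenoxy)dimethylsilane
Conditions: TBSCl, imidazole, DMF, 23 °C
Reagents that add atoms: tert-butyl(chloro)dimethylsilane, CC(C)(C)[Si](C)(C)Cl
Why: Imidazole-promoted silyl ether formation protects the phenol for the carbonylation and the bromination; no stereocentre is formed.

Step 8
Reactants: 12 (3R,3aS,4R,8aS)-6,8a-dimethyl-3-(propan-2-yl)-1,2,3,3a,4,5,8,8a-octahydroazulene-3,4-diol; 14 tert-butyl(4-iodophenoxy)dimethylsilane (1.3 equiv)
Product: 15 (3R,3aS,4R,8aS)-3-hydroxy-6,8a-dimethyl-3-(propan-2-yl)-1,2,3,3a,4,5,8,8a-octahydroazulen-4-yl 4-[(tert-butyldimethylsilyl)oxy]benzoate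
Conditions: Pd(OAc)2 (5 mol %), Xantphos (6 mol %), CO (1 atm), Et3N, DMAP (20 mol %), toluene, 80 °C
Reagents that add atoms: carbon monoxide, [C-]#[O+]
Why: Palladium-catalysed alkoxycarbonylation of an aryl iodide (carbonylative esterification): oxidative addition, CO insertion and alcoholysis of the acylpalladium by the secondary C-6 hydroxyl (the tertiary C-4 hydroxyl is too hindered) build the aryl ester without touching the C-6–O bond, so C-6 keeps its configuration.

Step 9
Reactants: 15 (3R,3aS,4R,8aS)-3-hydroxy-6,8a-dimethyl-3-(propan-2-yl)-1,2,3,3a,4,5,8,8a-octahydroazulen-4-yl 4-[(tert-butyldimethylsilyl)oxy]benzoate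
Product: 18 (1S,4R,5S,6R,8R,9S)-8,9-epoxy-4-hydroxydaucan-6-yl 4-hydroxybenzoate (CNP0163817.4), via bromohydrin 16 (not isolated), via silyl epoxide 17 (not isolated)
Conditions: NBS (1.1 equiv), THF–H2O (4:1), 0 °C; then K2CO3, MeOH, 0 → 23 °C; aq NH4Cl
Reagents that add atoms: water, O
Why: Bromohydrin formation followed by base-induced oxirane closure (halohydrin route): Br+ engages the alkene on the α face, anti to the pseudo-axial C-1 methyl group, water opens the bromonium ion from the β face, and carbonate closes the ring by intramolecular SN2 displacement with inversion at C-9, which places the oxirane oxygen on the β face (8R,9S); the same methanolic carbonate cleaves the aryl silyl ether, while the benzoate, deactivated as its para-phenoxide, survives.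

## Compound list

1 | methyl 2-methylpropanoate | COC(=O)C(C)C | starting material
2 | 1-(propan-2-yl)cyclopropan-1-ol | CC(C)C1(O)CC1 | intermediate
3 | 3-methylcyclohex-2-en-1-one | CC1=CC(=O)CCC1 | starting material
4 | bis(4-methyl-3-oxopentyl)zinc (zinc homoenolate, in equilibrium with its cyclopropoxide form; not isolated) | CC(C)C(=O)CC[Zn]CCC(=O)C(C)C | intermediate
5 | zinc enolate (C-5=C-6) of (R)-3-methyl-3-(4-methyl-3-oxopentyl)cyclohexan-1-one (not isolated) | CC(C)C(=O)CC[C@@]1(C)CCCC(O[Zn]CCC(=O)C(C)C)=C1 | intermediate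
6 | (3R,3aR,7aR)-3-hydroxy-7a-methyl-3-(propan-2-yl)octahydro-4H-inden-4-one (cis-fused; OH cis to the ketone-bearing bond) | CC(C)[C@]1(O)CC[C@@]2(C)CCCC(=O)[C@H]21 | intermediate
7 | (3R,3aR,7aR)-3-hydroxy-5,7a-dimethyl-3-(propan-2-yl)octahydro-4H-inden-4-one (both C-5 epimers, indene numbering) | CC(C)[C@]1(O)CC[C@@]2(C)CCC(C)C(=O)[C@H]21 | intermediate
8 | 7 as its tertiary trimethylsilyl ether and C-4/C-5 (indene numbering) trimethylsilyl enol ether; ring-fusion and carbinol centres as in 7 (not isolated) | CC(C)[C@]1(O[Si](C)(C)C)CC[C@@]2(C)CCC(C)=C(O[Si](C)(C)C)[C@H]21 | intermediate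
9 | (3R,3aR,7aS)-5,7a-dimethyl-3-(propan-2-yl)-3-[(trimethylsilyl)oxy]-1,2,3,3a,7,7a-hexahydro-4H-inden-4-one | CC(C)[C@]1(O[Si](C)(C)C)CC[C@@]2(C)CC=C(C)C(=O)[C@H]21 | intermediate
10 | (3R,3aR,8aS)-6,8a-dimethyl-3-(propan-2-yl)-5-(trimethylsilyl)-3-[(trimethylsilyl)oxy]-2,3,3a,5,8,8a-hexahydroazulen-4(1H)-one (C-5 epimers; not isolated) | CC(C)[C@]1(O[Si](C)(C)C)CC[C@@]2(C)CC=C(C)C([Si](C)(C)C)C(=O)[C@H]21 | intermediate
11 | (3R,3aR,8aS)-3-hydroxy-6,8a-dimethyl-3-(propan-2-yl)-2,3,3a,5,8,8a-hexahydroazulen-4(1H)-one | CC(C)[C@]1(O)CC[C@@]2(C)CC=C(C)CC(=O)[C@H]21 | intermediate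
12 | (3R,3aS,4R,8aS)-6,8a-dimethyl-3-(propan-2-yl)-1,2,3,3a,4,5,8,8a-octahydroazulene-3,4-diol | CC(C)[C@]1(O)CC[C@@]2(C)CC=C(C)C[C@@H](O)[C@H]21 | intermediate
13 | 4-iodophenol | Oc1ccc(I)cc1 | starting material
14 | tert-butyl(4-iodophenoxy)dimethylsilane | CC(C)(C)[Si](C)(C)Oc1ccc(I)cc1 | intermediate
15 | (3R,3aS,4R,8aS)-3-hydroxy-6,8a-dimethyl-3-(propan-2-yl)-1,2,3,3a,4,5,8,8a-octahydroazulen-4-yl 4-[(tert-butyldimethylsilyl)oxy]benzoate | CC(C)[C@]1(O)CC[C@@]2(C)CC=C(C)C[C@@H](OC(=O)c3ccc(O[Si](C)(C)C(C)(C)C)cc3)[C@H]21 | intermediate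
16 | (1S,4R,5S,6R,8R,9R)-9-bromo-4,8-dihydroxydaucan-6-yl 4-[(tert-butyldimethylsilyl)oxy]benzoate (8β-OH, 9α-Br; not isolated) | CC(C)[C@]1(O)CC[C@@]2(C)C[C@@H](Br)[C@](C)(O)C[C@@H](OC(=O)c3ccc(O[Si](C)(C)C(C)(C)C)cc3)[C@H]21 | intermediate
17 | (1S,4R,5S,6R,8R,9S)-8,9-epoxy-4-hydroxydaucan-6-yl 4-[(tert-butyldimethylsilyl)oxy]benzoate (not isolated) | CC(C)[C@]1(O)CC[C@@]2(C)C[C@@H]3O[C@]3(C)C[C@@H](OC(=O)c3ccc(O[Si](C)(C)C(C)(C)C)cc3)[C@H]21 | intermediate
18 | (1S,4R,5S,6R,8R,9S)-8,9-epoxy-4-hydroxydaucan-6-yl 4-hydroxybenzoate (CNP0163817.4) | CC(C)[C@]1(O)CC[C@@]2(C)C[C@@H]3O[C@]3(C)C[C@@H](OC(=O)c3ccc(O)cc3)[C@H]21 | target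

## Step count and risks

Total steps: 9. Longest linear sequence: 8 (steps 1–6, 8, 9; step 7 is a one-step side branch).

Three steps most likely to fail:

Step 2 (proposed new annulation). The risks are slow transfer of the chelated homoenolate from zinc to copper, β-hydride loss from the copper alkyl, low enantioselectivity, and retro-aldol opening of the aldolate. The fallback uses known chemistry only, sets out from 3 and comes back at 6. Copper/imidazolinium-catalysed asymmetric conjugate addition of (4-methylpent-3-en-1-yl)magnesium bromide (from 5-bromo-2-methylpent-2-ene, seven non-hydrogen atoms) to 3 gives (R)-3-methyl-3-(4-methylpent-3-en-1-yl)cyclohexan-1-one F1. mCPBA epoxidises the trisubstituted alkene to (3R)-3-[2-(3,3-dimethyloxiran-2-yl)ethyl]-3-methylcyclohexan-1-one F2. BF3·OEt2 in CH2Cl2 at −78 °C then induces the Meinwald rearrangement with hydride shift to the diketone (R)-3-methyl-3-(4-methyl-3-oxopentyl)cyclohexan-1-one F3. KOH in MeOH at 0 °C (or pyrrolidine/AcOH) closes the five-membered ring by intramolecular aldol addition to give 6. In this fallback, regio- and diastereocontrol rest on the stability of the hydrogen-bonded cis-ketol and not on a regiodefined enolate.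

Step 5 (ring expansion). The risks are slow addition to the hindered carbonyl, competing migration of C-5, and drift of the alkene into conjugation. The fallback sets out from 9 and comes back at 11. LiCHBr2 (from CH2Br2 and LiN(iPr)2, THF, −78 °C) adds to the C-6 carbonyl to give the dibromomethyl carbinol of 9 F4. n-BuLi (2.2 equiv, −95 → −78 °C) turns it into the β-oxido carbenoid, which rearranges by 1,2-shift of the alkenyl carbon to the ring-expanded dienolate. An AcOH quench gives the trimethylsilyl ether of 11 F5, and Bu4NF/AcOH gives 11.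

Step 9 (face of the oxirane). The risks are bromonium formation on the β face, which would end in the 8α,9α-oxide, and bromoetherification by the C-4 hydroxyl. The fallback sets out from 15 and comes back at 18 through 17. If the electrophile proves to prefer the β face, direct oxygen transfer with mCPBA/NaHCO3 in CH2Cl2 at 0 °C (or dimethyldioxirane) puts the oxygen on that same β face and gives 17 in one operation. K2CO3 in MeOH then gives 18. No compound outside the list is made.

Further compounds
F1 | step 2 | (R)-3-methyl-3-(4-methylpent-3-en-1-yl)cyclohexan-1-one | CC(C)=CCC[C@@]1(C)CCCC(=O)C1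
F2 | step 2 | (3R)-3-[2-(3,3-dimethyloxiran-2-yl)ethyl]-3-methylcyclohexan-1-one (oxirane carbon unassigned) | CC1(C)OC1CC[C@@]2(C)CCCC(=O)C2
F3 | step 2 | (R)-3-methyl-3-(4-methyl-3-oxopentyl)cyclohexan-1-one | CC(C)C(=O)CC[C@@]1(C)CCCC(=O)C1
F4 | step 5 | 4-(dibromomethyl)-5,7a-dimethyl-3-(propan-2-yl)-3-[(trimethylsilyl)oxy]-2,3,3a,4,7,7a-hexahydro-1H-inden-4-ol, centres C-3, C-3a and C-7a as in 9, C-4 unassigned | CC(C)[C@]1(O[Si](C)(C)C)CC[C@@]2(C)CC=C(C)C(O)(C(Br)Br)[C@H]21
F5 | step 5 | (3R,3aR,8aS)-6,8a-dimethyl-3-(propan-2-yl)-3-[(trimethylsilyl)oxy]-2,3,3a,5,8,8a-hexahydroazulen-4(1H)-one | CC(C)[C@]1(O[Si](C)(C)C)CC[C@@]2(C)CC=C(C)CC(=O)[C@H]21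
F0 | step 9 | none | none
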